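**Plan**

- Ring labels: ring B is the central butanoylphloroglucinol, ring C the outer ring with OMe next to the bridge, ring A the outer ring with OMe next to its butanoyl group (a1 bridge carbon, a2 C–OH, a3 C–Me, a4 C–OMe, a5 C–butanoyl, a6 C–OH).
- Cuts, in order: the five O-benzyl groups, the a5–acyl bond (Houben–Hoesch), the a6 O–Si bond, then a2–a3 and a4–a5 of ring A. Because a3 (Me) and a4 (OMe) are neighbours, they are the two carbons of 1-methoxyprop-1-yne; what remains is a 3-silyloxycyclobutenone holding a1, a2, a5 and a6.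
- Further cuts: the cyclobutenone to an arylpropanoyl ketene plus a silyloxyacetylene, the propanoic chain to acrylic acid (ring B–CH2 bond), the B–C methylene bridge (Mannich base/quinone methide), and ring C to 2-methylphloroglucinol.
- Forward: ring C (acylation, para-O-methylation), B–C dimer, dihydrocoumarin, benzyl protection and free acid, cyclobutenone, ring A by benzannulation with removal of the silyl group in the same flask, butanoyl group on a5, debenzylation.
- Stereochemistry: the target has no stereocentre; the only one formed on the way (C4 of the cyclobutenone, racemic) becomes the aromatic carbon a1.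

Key step: step 11

Abbreviation: Ar = 2,4,6-tris(benzyloxy)-3-butanoyl-5-{[2,4-bis(benzyloxy)-3-butanoyl-6-methoxy-5-methylphenyl]methyl}phenyl (ring B with the ring C arm, fully benzylated).

Assumption: in step 5 the lactone is taken to close on the ring B hydroxyl para to the butanoyl group; the isomeric lactone would give the same open-chain benzyl ester after step 6.

**Route**

Step 1
Reactants: 1 2-methylbenzene-1,3,5-triol
Product: 2 1-(2,4,6-trihydroxy-3-methylphenyl)butan-1-one
Conditions: n-PrCOCl (1.1 equiv), AlCl3 (3 equiv), PhNO2–CH2Cl2, 0 °C → 40 °C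
Reagents that add atoms: butanoyl chloride (CCCC(=O)Cl)
Why: Friedel–Crafts acylation of a phloroglucinol; the two free ring carbons of 1 are equivalent and the first acyl group deactivates the ring against a second.

Step 2
Reactants: 2 1-(2,4,6-trihydroxy-3-methylphenyl)butan-1-one
Product: 3 1-(2,6-dihydroxy-4-methoxy-3-methylphenyl)butan-1-one (aspidinol)
Conditions: Me2SO4 (1.0 equiv), K2CO3 (1.1 equiv), acetone, rt
Reagents that add atoms: dimethyl sulfate (COS(=O)(=O)OC)
Why: Williamson methylation with one equivalent; the hydroxyl para to the ketone is the most acidic and is not held in a hydrogen bond to the carbonyl, so it should react first.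

Step 3
Reactants: 3 1-(2,6-dihydroxy-4-methoxy-3-methylphenyl)butan-1-one
Product: 4 1-[3-[(dimethylamino)methyl]-2,6-dihydroxy-4-methoxy-5-methylphenyl]butan-1-one
Conditions: CH2(NMe2)2 (1.2 equiv), 1,4-dioxane, rt → 50 °C
Reagents that add atoms: bis(dimethylamino)methane (CN(C)CN(C)C)
Why: phenolic Mannich reaction at the single free ring carbon of 3, which lies ortho to a hydroxyl.

Step 4
Reactants: 4 1-[3-[(dimethylamino)methyl]-2,6-dihydroxy-4-methoxy-5-methylphenyl]butan-1-one; 5 1-(2,4,6-trihydroxyphenyl)butan-1-one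
Product: 7 1-[3-[(3-butanoyl-2,4,6-trihydroxyphenyl)methyl]-2,6-dihydroxy-4-methoxy-5-methylphenyl]butan-1-one, via quinone methide 6 (not isolated)
Conditions: 5 (3 equiv), 1,4-dioxane, 100 °C, argon
Reagents that add atoms: none
Why: thermal loss of dimethylamine from the phenolic Mannich base gives the ortho-quinone methide, which a free ring carbon of 5 attacks in a Michael-type Friedel–Crafts alkylation; the excess of 5 limits double alkylation.

Step 5
Reactants: 7 B–C dimer; 8 prop-2-enoic acid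
Product: 10 6-butanoyl-8-[(3-butanoyl-2,4-dihydroxy-6-methoxy-5-methylphenyl)methyl]-5,7-dihydroxy-3,4-dihydro-2H-chromen-2-one, via hydroxy acid 9 (not isolated)
Conditions: 8 (3 equiv), Amberlyst-15 (sulfonic acid resin), hydroquinone (trace), toluene–1,4-dioxane, 100 °C
Reagents that add atoms: none
Why: acid-catalysed conjugate hydroarylation (Friedel–Crafts type) of acrylic acid at the only unsubstituted ring carbon of 7, followed by lactonisation of the hydroxy acid to the dihydrocoumarin with loss of water.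

Step 6
Reactants: 10 dihydrocoumarin
Product: 12 benzyl 3-Ar-propanoate, via benzyl ester pentaphenol 11 (not isolated)
Conditions: BnOH (5 equiv), BnBr (8 equiv), K2CO3 (10 equiv), Bu4NI (cat.), DMF, 60 °C, argon
Reagents that add atoms: benzyl alcohol (OCc1ccccc1); benzyl bromide (BrCc1ccccc1)
Why: carbonate-mediated alcoholysis of the activated aryl lactone by benzyl alcohol, then Williamson benzylation of all five phenols in a dipolar aprotic solvent, which favours O- over C-alkylation.

Step 7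
Reactants: 12 benzyl 3-Ar-propanoate
Product: 13 3-Ar-propanoic acid
Conditions: LiOH, THF–MeOH–H2O, rt; then 1 M HCl to pH 3
Reagents that add atoms: lithium hydroxide ([Li+].[OH-])
Why: saponification of an unhindered primary alkyl ester; aryl benzyl ethers and the flanked aryl ketones are inert to hydroxide at room temperature.

Step 8
Reactants: 14 ethyne
Product: 17 ethynyloxytri(propan-2-yl)silane, via lithium acetylide 15 (not isolated), via lithium ethynolate 16 (not isolated)
Conditions: n-BuLi, THF, −78 °C; LiOOt-Bu (from t-BuOOH and LiN(SiMe3)2), −78 → −20 °C; i-Pr3SiOSO2CF3, −78 → 0 °C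
Reagents that add atoms: tert-butyl hydroperoxide (CC(C)(C)OO); tri(propan-2-yl)silyl trifluoromethanesulfonate (CC(C)[Si](C(C)C)(C(C)C)OS(=O)(=O)C(F)(F)F)
Why: electrophilic oxygenation of a lithium acetylide by lithium tert-butyl peroxide to the ynolate, then O-silylation by the bulky silyl triflate; this is the established route from terminal alkynes to silyl ynol ethers, applied here to ethyne itself.

Step 9
Reactants: 13 3-Ar-propanoic acid; 17 ethynyloxytri(propan-2-yl)silane
Product: 20 4-(Ar-methyl)-3-[tri(propan-2-yl)silyloxy]cyclobut-2-en-1-one (racemic), via acid chloride 18 (not isolated), via ketene 19 (not isolated)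
Conditions: (COCl)2, DMF (cat.), CH2Cl2, 0 °C → rt, evaporate; then 17 (2 equiv), Et3N (1.5 equiv), THF, 0 °C → rt
Reagents that add atoms: none
Why: acid chloride formation, dehydrochlorination to the aldoketene and [2+2] cycloaddition with the silyl ynol ether, in which the ketene carbonyl carbon bonds to the nucleophilic CH terminus, so the silyloxy carbon ends next to the carbon bearing the Ar-methyl group; that carbon is formed racemic and becomes aromatic in step 11.

Step 10
Reactants: 21 2-chloro-1,1-dimethoxyethane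
Product: 24 1-methoxyprop-1-yne, via chlorovinyl ether 22 (not isolated), via sodium methoxyethynide 23 (not isolated)
Conditions: NaNH2 (3 equiv), liquid NH3, −33 °C; then MeI, −33 °C; distil
Reagents that add atoms: iodomethane (CI)
Why: two base-induced β-eliminations (methanol, then HCl) give the sodium alkoxyacetylide, which is C-methylated in liquid ammonia; this is the classical alkoxyalkyne synthesis.

Step 11
Reactants: 20 silyloxycyclobutenone; 24 1-methoxyprop-1-yne
Product: 30 2-(Ar-methyl)-5-methoxy-4-methylbenzene-1,3-diol, via vinylketene 25 (not isolated), via vinylcyclobutenone 26 (not isolated), via dienylketene 27 (not isolated), via cyclohexadienone 28 (not isolated), via silyl ether phenol 29 (not isolated)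
Conditions: 24 (3 equiv), toluene, 110 °C, sealed tube, argon; evaporate; then Bu4NF (1.1 equiv), AcOH (1.1 equiv), THF, 0 °C
Reagents that add atoms: none
Why: Four-electron electrocyclic opening of 20 (breaking the future a1–a2 bond) gives vinylketene 25, whose carbonyl carbon bonds to the nucleophilic, methyl-bearing carbon of the ynol ether in a [2+2] cycloaddition that forms a2–a3 and a4–a5 in 26. A second four-electron opening gives dienylketene 27, ring A closes by thermal six-electron disrotatory electrocyclisation that remakes a1–a2, and dienone 28 tautomerises to phenol 29. The closest known reaction is the Danheiser benzannulation of cyclobutenones with alkoxyalkynes, run here on a less common 3-silyloxy-4-alkyl cyclobutenone. No stereocentre is created, and the racemic centre of 20 becomes the aromatic carbon a1. The selectivity needed is the regiochemistry of the ketene–alkyne cycloaddition, which the polarity of the ynol ether secures, so that OMe ends on a4 and Me on a3; the methoxyalkyne cannot lose an alkene by retro-ene reaction, and the neutral thermal conditions spare the ketones and benzyl ethers. Buffered fluoride then cleaves the aryl silyl ether of 29 in the same flask, since the silyl group has no further role, and the acetic acid keeps the phenoxide and the enolisable ketones away from base.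

Step 12
Reactants: 30 ring A diol
Product: 32 1-[3-(Ar-methyl)-2,4-dihydroxy-6-methoxy-5-methylphenyl]butan-1-one, via ketiminium chloride 31 (not isolated)
Conditions: n-PrCN (3 equiv), ZnCl2, HCl (g), Et2O–CH2Cl2, 0 °C; then H2O–1,4-dioxane, 80 °C
Reagents that add atoms: butanenitrile (CCCC#N); water (O)
Why: Houben–Hoesch acylation of a phloroglucinol-type ring at a5, its only unsubstituted carbon (ortho to OH and OMe, para to OH); rings B and C carry no ring hydrogen, and any benzyl ether lost to dry HCl would only anticipate the final deprotection.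

Step 13
Reactants: 32 pentabenzyl ether of the target
Product: 33 1-[3-[(3-butanoyl-2,4-dihydroxy-6-methoxy-5-methylphenyl)methyl]-5-[(3-butanoyl-2,6-dihydroxy-4-methoxy-5-methylphenyl)methyl]-2,4,6-trihydroxyphenyl]butan-1-one (CNP0171986.0)
Conditions: H2 (1 atm), Pd/C (10 % palladium on carbon), EtOAc–MeOH, rt
Reagents that add atoms: none
Why: hydrogenolysis of five aryl benzyl ethers; aryl ketones chelated to ortho-hydroxyls and the diarylmethane bridges are not expected to be reduced under these mild conditions.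

**Compound list**

1 | 2-methylbenzene-1,3,5-triol | Cc1c(O)cc(O)cc1O | starting material
2 | 1-(2,4,6-trihydroxy-3-methylphenyl)butan-1-one | CCCC(=O)c1c(O)cc(O)c(C)c1O | intermediate
3 | 1-(2,6-dihydroxy-4-methoxy-3-methylphenyl)butan-1-one | CCCC(=O)c1c(O)cc(OC)c(C)c1O | intermediate
4 | 1-[3-[(dimethylamino)methyl]-2,6-dihydroxy-4-methoxy-5-methylphenyl]butan-1-one | CCCC(=O)c1c(O)c(CN(C)C)c(OC)c(C)c1O | intermediate
5 | 1-(2,4,6-trihydroxyphenyl)butan-1-one | CCCC(=O)c1c(O)cc(O)cc1O | starting material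
6 | 2-butanoyl-3-hydroxy-5-methoxy-4-methyl-6-methylidenecyclohexa-2,4-dien-1-one | CCCC(=O)C1=C(O)C(C)=C(OC)C(=C)C1=O | intermediate
7 | 1-[3-[(3-butanoyl-2,4,6-trihydroxyphenyl)methyl]-2,6-dihydroxy-4-methoxy-5-methylphenyl]butan-1-one | CCCC(=O)c1c(O)cc(O)c(Cc2c(O)c(C(=O)CCC)c(O)c(C)c2OC)c1O | intermediate
8 | prop-2-enoic acid | C=CC(=O)O | starting material
9 | 3-[3-butanoyl-5-[(3-butanoyl-2,4-dihydroxy-6-methoxy-5-methylphenyl)methyl]-2,4,6-trihydroxyphenyl]propanoic acid | OC(=O)CCc1c(O)c(C(=O)CCC)c(O)c(Cc2c(O)c(C(=O)CCC)c(O)c(C)c2OC)c1O | intermediate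
10 | 6-butanoyl-8-[(3-butanoyl-2,4-dihydroxy-6-methoxy-5-methylphenyl)methyl]-5,7-dihydroxy-3,4-dihydro-2H-chromen-2-one | O=C1CCc2c(O1)c(Cc3c(O)c(C(=O)CCC)c(O)c(C)c3OC)c(O)c(C(=O)CCC)c2O | intermediate
11 | benzyl 3-[3-butanoyl-5-[(3-butanoyl-2,4-dihydroxy-6-methoxy-5-methylphenyl)methyl]-2,4,6-trihydroxyphenyl]propanoate | O=C(OCc1ccccc1)CCc1c(O)c(C(=O)CCC)c(O)c(Cc2c(O)c(C(=O)CCC)c(O)c(C)c2OC)c1O | intermediate
12 | benzyl 3-Ar-propanoate | O=C(OCc1ccccc1)CCc1c(OCc2ccccc2)c(C(=O)CCC)c(OCc2ccccc2)c(Cc2c(OCc3ccccc3)c(C(=O)CCC)c(OCc3ccccc3)c(C)c2OC)c1OCc1ccccc1 | intermediate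
13 | 3-Ar-propanoic acid | OC(=O)CCc1c(OCc2ccccc2)c(C(=O)CCC)c(OCc2ccccc2)c(Cc2c(OCc3ccccc3)c(C(=O)CCC)c(OCc3ccccc3)c(C)c2OC)c1OCc1ccccc1 | intermediate
14 | ethyne | C#C | starting material
15 | lithium acetylide | [Li]C#C | intermediate
16 | lithium ethynolate | [Li+].[O-]C#C | intermediate
17 | ethynyloxytri(propan-2-yl)silane | C#CO[Si](C(C)C)(C(C)C)C(C)C | intermediate
18 | 3-Ar-propanoyl chloride | ClC(=O)CCc1c(OCc2ccccc2)c(C(=O)CCC)c(OCc2ccccc2)c(Cc2c(OCc3ccccc3)c(C(=O)CCC)c(OCc3ccccc3)c(C)c2OC)c1OCc1ccccc1 | intermediate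
19 | 3-Ar-prop-1-en-1-one (ketene) | O=C=CCc1c(OCc2ccccc2)c(C(=O)CCC)c(OCc2ccccc2)c(Cc2c(OCc3ccccc3)c(C(=O)CCC)c(OCc3ccccc3)c(C)c2OC)c1OCc1ccccc1 | intermediate
20 | 4-(Ar-methyl)-3-[tri(propan-2-yl)silyloxy]cyclobut-2-en-1-one (racemic, one enantiomer drawn) | O=C1C=C(O[Si](C(C)C)(C(C)C)C(C)C)[C@@H]1Cc1c(OCc2ccccc2)c(C(=O)CCC)c(OCc2ccccc2)c(Cc2c(OCc3ccccc3)c(C(=O)CCC)c(OCc3ccccc3)c(C)c2OC)c1OCc1ccccc1 | intermediate
21 | 2-chloro-1,1-dimethoxyethane | COC(CCl)OC | starting material
22 | 1-chloro-2-methoxyethene | COC=CCl | intermediate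
23 | sodium methoxyethynide | [Na+].[C-]#COC | intermediate
24 | 1-methoxyprop-1-yne | CC#COC | intermediate
25 | 5-Ar-3-[tri(propan-2-yl)silyloxy]penta-1,3-dien-1-one (vinylketene) | O=C=CC(O[Si](C(C)C)(C(C)C)C(C)C)=CCc1c(OCc2ccccc2)c(C(=O)CCC)c(OCc2ccccc2)c(Cc2c(OCc3ccccc3)c(C(=O)CCC)c(OCc3ccccc3)c(C)c2OC)c1OCc1ccccc1 | intermediate
26 | 4-{3-Ar-1-[tri(propan-2-yl)silyloxy]prop-1-enyl}-3-methoxy-2-methylcyclobut-2-en-1-one (racemic) | O=C1C(C)=C(OC)C1C(O[Si](C(C)C)(C(C)C)C(C)C)=CCc1c(OCc2ccccc2)c(C(=O)CCC)c(OCc2ccccc2)c(Cc2c(OCc3ccccc3)c(C(=O)CCC)c(OCc3ccccc3)c(C)c2OC)c1OCc1ccccc1 | intermediate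
27 | 7-Ar-3-methoxy-2-methyl-5-[tri(propan-2-yl)silyloxy]hepta-1,3,5-trien-1-one (dienylketene) | O=C=C(C)C(OC)=CC(O[Si](C(C)C)(C(C)C)C(C)C)=CCc1c(OCc2ccccc2)c(C(=O)CCC)c(OCc2ccccc2)c(Cc2c(OCc3ccccc3)c(C(=O)CCC)c(OCc3ccccc3)c(C)c2OC)c1OCc1ccccc1 | intermediate
28 | 6-(Ar-methyl)-3-methoxy-2-methyl-5-[tri(propan-2-yl)silyloxy]cyclohexa-2,4-dien-1-one (racemic) | O=C1C(C)=C(OC)C=C(O[Si](C(C)C)(C(C)C)C(C)C)C1Cc1c(OCc2ccccc2)c(C(=O)CCC)c(OCc2ccccc2)c(Cc2c(OCc3ccccc3)c(C(=O)CCC)c(OCc3ccccc3)c(C)c2OC)c1OCc1ccccc1 | intermediate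
29 | 2-(Ar-methyl)-5-methoxy-6-methyl-3-[tri(propan-2-yl)silyloxy]phenol | Cc1c(O)c(Cc2c(OCc3ccccc3)c(C(=O)CCC)c(OCc3ccccc3)c(Cc3c(OCc4ccccc4)c(C(=O)CCC)c(OCc4ccccc4)c(C)c3OC)c2OCc2ccccc2)c(O[Si](C(C)C)(C(C)C)C(C)C)cc1OC | intermediate
30 | 2-(Ar-methyl)-5-methoxy-4-methylbenzene-1,3-diol | Cc1c(O)c(Cc2c(OCc3ccccc3)c(C(=O)CCC)c(OCc3ccccc3)c(Cc3c(OCc4ccccc4)c(C(=O)CCC)c(OCc4ccccc4)c(C)c3OC)c2OCc2ccccc2)c(O)cc1OC | intermediate
31 | 1-[3-(Ar-methyl)-2,4-dihydroxy-6-methoxy-5-methylphenyl]butan-1-iminium chloride | Cc1c(O)c(Cc2c(OCc3ccccc3)c(C(=O)CCC)c(OCc3ccccc3)c(Cc3c(OCc4ccccc4)c(C(=O)CCC)c(OCc4ccccc4)c(C)c3OC)c2OCc2ccccc2)c(O)c(C(=[NH2+])CCC)c1OC.[Cl-] | intermediate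
32 | 1-[3-(Ar-methyl)-2,4-dihydroxy-6-methoxy-5-methylphenyl]butan-1-one | Cc1c(O)c(Cc2c(OCc3ccccc3)c(C(=O)CCC)c(OCc3ccccc3)c(Cc3c(OCc4ccccc4)c(C(=O)CCC)c(OCc4ccccc4)c(C)c3OC)c2OCc2ccccc2)c(O)c(C(=O)CCC)c1OC | intermediate
33 | 1-[3-[(3-butanoyl-2,4-dihydroxy-6-methoxy-5-methylphenyl)methyl]-5-[(3-butanoyl-2,6-dihydroxy-4-methoxy-5-methylphenyl)methyl]-2,4,6-trihydroxyphenyl]butan-1-one | CCCC(=O)c1c(O)c(Cc2c(O)c(C)c(OC)c(C(=O)CCC)c2O)c(O)c(Cc2c(O)c(C(=O)CCC)c(O)c(C)c2OC)c1O | target

**Step count**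

Total: 13 steps. Longest linear sequence: 11 steps (steps 1–7, 9, 11–13); steps 8 and 10 prepare the two alkynes.

**Steps most likely to fail**

Step 11. The donor-stabilised cyclobutenone may open too slowly, or its silyl enol ether may be lost by adventitious hydrolysis, so that the vinylketene is consumed by the product phenol before it meets the alkyne. The fallback gives up the annulation and attaches a preformed ring A by quinone methide alkylation; it sets out from 2 and 7 and comes back at 33. Compound 2 is treated with MOMCl and i-Pr2NEt to give 1-[2-hydroxy-4,6-bis(methoxymethoxy)-3-methylphenyl]butan-1-one F1, in which the chelated hydroxyl between ketone and methyl is expected to stay free. Methylation (MeI, K2CO3, DMF) gives 1-[2-methoxy-4,6-bis(methoxymethoxy)-3-methylphenyl]butan-1-one F2, and HCl in methanol frees 1-(4,6-dihydroxy-2-methoxy-3-methylphenyl)butan-1-one F3. A Mannich reaction with bis(dimethylamino)methane gives 1-[3-[(dimethylamino)methyl]-2,4-dihydroxy-6-methoxy-5-methylphenyl]butan-1-one F4, which on heating with 7 in dioxane should alkylate the one free carbon of ring B and give 33 directly.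

Step 6. Benzylation may go partly on carbon, dearomatising the fully substituted rings, or may stop before the chelated, doubly flanked hydroxyls are etherified. The fallback sets out from 10 and comes back at 12. The four phenols of 10 are etherified under Mitsunobu conditions (BnOH, PPh3, DIAD, THF), which form only aryl–oxygen bonds, to give 5,7-bis(benzyloxy)-8-{[2,4-bis(benzyloxy)-3-butanoyl-6-methoxy-5-methylphenyl]methyl}-6-butanoyl-3,4-dihydro-2H-chromen-2-one F5. The lactone serves meanwhile as protecting group for the fifth phenol and the acid. Alcoholysis with benzyl alcohol and K2CO3 in DMF, with BnBr present to trap the single phenoxide, then gives 12.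

Step 5. The acid may cleave or scramble the methylene bridge by retro-Friedel–Crafts reaction, or the acyl-deactivated ring may add so slowly that acrylic acid polymerises. The fallback uses quinone methide chemistry under near-neutral conditions; it sets out from 7 and comes back at 10. A Mannich reaction at the free ring B carbon gives 1-[3-[(3-butanoyl-5-[(dimethylamino)methyl]-2,4,6-trihydroxyphenyl)methyl]-2,6-dihydroxy-4-methoxy-5-methylphenyl]butan-1-one F6. Heating F6 with Meldrum's acid in toluene should give, by Michael addition to the quinone methide and lactonisation with loss of acetone, 6-butanoyl-8-[(3-butanoyl-2,4-dihydroxy-6-methoxy-5-methylphenyl)methyl]-5,7-dihydroxy-2-oxo-3,4-dihydro-2H-chromene-3-carboxylic acid F7. Decarboxylation in warm pyridine then gives 10.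

**Further compounds**

F1 | step 11 | 1-[2-hydroxy-4,6-bis(methoxymethoxy)-3-methylphenyl]butan-1-one | CCCC(=O)c1c(O)c(C)c(OCOC)cc1OCOC
F2 | step 11 | 1-[2-methoxy-4,6-bis(methoxymethoxy)-3-methylphenyl]butan-1-one | CCCC(=O)c1c(OC)c(C)c(OCOC)cc1OCOC
F3 | step 11 | 1-(4,6-dihydroxy-2-methoxy-3-methylphenyl)butan-1-one | CCCC(=O)c1c(OC)c(C)c(O)cc1O
F4 | step 11 | 1-[3-[(dimethylamino)methyl]-2,4-dihydroxy-6-methoxy-5-methylphenyl]butan-1-one | CCCC(=O)c1c(OC)c(C)c(O)c(CN(C)C)c1O
F5 | step 6 | 5,7-bis(benzyloxy)-8-{[2,4-bis(benzyloxy)-3-butanoyl-6-methoxy-5-methylphenyl]methyl}-6-butanoyl-3,4-dihydro-2H-chromen-2-one | O=C1CCc2c(O1)c(Cc3c(OCc4ccccc4)c(C(=O)CCC)c(OCc4ccccc4)c(C)c3OC)c(OCc3ccccc3)c(C(=O)CCC)c2OCc2ccccc2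
F6 | step 5 | 1-[3-[(3-butanoyl-5-[(dimethylamino)methyl]-2,4,6-trihydroxyphenyl)methyl]-2,6-dihydroxy-4-methoxy-5-methylphenyl]butan-1-one | CCCC(=O)c1c(O)c(CN(C)C)c(O)c(Cc2c(O)c(C(=O)CCC)c(O)c(C)c2OC)c1O
F7 | step 5 | 6-butanoyl-8-[(3-butanoyl-2,4-dihydroxy-6-methoxy-5-methylphenyl)methyl]-5,7-dihydroxy-2-oxo-3,4-dihydro-2H-chromene-3-carboxylic acid (racemic) | O=C1Oc2c(Cc3c(O)c(C(=O)CCC)c(O)c(C)c3OC)c(O)c(C(=O)CCC)c(O)c2CC1C(O)=O
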